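**Retrosynthetic overview**

1. The strategy rests on the 2-pyrone ring (O1', C2'–C6'): it is substituted only at C4' and C6' and carries hydrogens on C3' and C5', so C2'–C3'–C4' with the exocyclic CH2 is an alk-2-ynoic acid and C5'–C6' a terminal alkyne.
2. Target 16 ⇐ 6'-silyloxymethyl pyrone 13 (desilylation, two oxidations) ⇐ gold cascade of alkynoic acid 10 with propargyl silyl ether 11, forming O1'–C6' and then C4'–C5'.
3. Acid 10 ⇐ silylalkyne 9 (fluoride, CO2) ⇐ trans-selective C3 propargylation of (R)-lactone 6 with bromide 7.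
4. Lactone 6 ⇐ Stobbe condensation of veratraldehyde 1 with dimethyl succinate 2, asymmetric hydrogenation (sets C4), ester reduction and lactonisation.
5. Ring order: butyrolactone first (step 3), pyrone second and last (step 6).

Key step: step 6

Remark: the lactone ring is numbered O1, C2 (carbonyl), C3, C4, C5 and the pyrone ring O1', C2' (carbonyl) to C6'; the target is the (3R,4R), 3,4-trans isomer.

**Route**

Step 1
Reactants: 1 veratraldehyde (3,4-dimethoxybenzaldehyde); 2 dimethyl succinate
Product: 3 (E)-4-(3,4-dimethoxyphenyl)-3-(methoxycarbonyl)but-3-enoic acid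
Conditions: NaOMe (1.3 equiv), MeOH, reflux; then aq HCl
Reagents that add atoms: none
Why: Stobbe condensation, in which the succinate enolate adds to the aldehyde, the aldolate closes to a paraconate lactone and base-induced ring opening leaves only the half-ester with the free acid on the CH2 arm, the E isomer being favoured (a minor Z isomer is tolerated by the next step).

Step 2
Reactants: 3 (E)-4-(3,4-dimethoxyphenyl)-3-(methoxycarbonyl)but-3-enoic acid
Product: 4 (R)-4-(3,4-dimethoxyphenyl)-3-(methoxycarbonyl)butanoic acid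
Conditions: H2 (5 bar), [Rh(cod)((S,S)-Et-DuPhos)]BF4 (0.5 mol %; ligand 1,2-bis[(2S,5S)-2,5-diethylphospholan-1-yl]benzene), NaOMe (0.1 equiv), MeOH, rt
Reagents that add atoms: none
Why: Rhodium-catalysed asymmetric hydrogenation of an itaconate-type half-ester, in which alkene and carboxylate chelate the cationic monovalent rhodium centre and the C2-symmetric (S,S)-bisphospholane directs H2 to one enantioface, which in the β-aryl itaconate series is expected to give the R acid and so sets the future C4 (the sense is to be confirmed by the sign of rotation of lactone 6, the (R,R)-ligand being equally available).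

Step 3
Reactants: 4 (R)-4-(3,4-dimethoxyphenyl)-3-(methoxycarbonyl)butanoic acid
Product: 6 (R)-4-(3,4-dimethoxybenzyl)dihydrofuran-2(3H)-one, via hydroxy acid 5 (not isolated)
Conditions: KOH (1.0 equiv), EtOH, 0 °C; then CaCl2, NaBH4, EtOH, −10 °C → rt; then 3 M HCl, rt
Reagents that add atoms: none
Why: Chemoselective ester reduction followed by acid-catalysed lactonisation, in which Ca(BH4)2 made in the flask reduces the methyl ester but not the potassium carboxylate and acidification closes hydroxy acid 5 to the five-membered lactone with the stereocentre carried over unchanged.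

Step 4
Reactants: 6 (R)-4-(3,4-dimethoxybenzyl)dihydrofuran-2(3H)-one; 7 3-bromo-1-(trimethylsilyl)prop-1-yne
Product: 9 (3R,4R)-4-(3,4-dimethoxybenzyl)-3-[3-(trimethylsilyl)prop-2-yn-1-yl]dihydrofuran-2(3H)-one, via lithium enolate 8 (not isolated)
Conditions: LiN(i-Pr)2 (1.1 equiv), THF, −78 °C; then 7 (1.3 equiv), DMPU (2 equiv), −78 → −40 °C
Reagents that add atoms: none
Why: Kinetic lactone enolate alkylation, in which the reactive propargylic bromide attacks the lithium enolate on the face anti to the C4 veratryl group and so sets C3 as R (3,4-trans), while the silyl cap suppresses SN2' attack and acetylide formation.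

Step 5
Reactants: 9 (3R,4R)-4-(3,4-dimethoxybenzyl)-3-[3-(trimethylsilyl)prop-2-yn-1-yl]dihydrofuran-2(3H)-one
Product: 10 4-[(3R,4R)-4-(3,4-dimethoxybenzyl)-2-oxotetrahydrofuran-3-yl]but-2-ynoic acid
Conditions: CsF (2 equiv), CO2 (1 atm), dry DMSO, rt; then 1 M HCl, 0 °C
Reagents that add atoms: carbon dioxide, O=C=O
Why: Fluoride-promoted desilylative carboxylation, in which fluoride attacks the trimethylsilyl group and the resulting alkynyl anion equivalent is trapped by CO2 as the caesium alkynoate, the weakly basic medium leaving the lactone intact and the trans arrangement at C3 and C4 being in any case the thermodynamic one.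

Step 6
Reactants: 10 4-[(3R,4R)-4-(3,4-dimethoxybenzyl)-2-oxotetrahydrofuran-3-yl]but-2-ynoic acid; 11 tert-butyldimethyl(prop-2-yn-1-yloxy)silane
Product: 13 (3R,4R)-3-{[6-({[tert-butyl(dimethyl)silyl]oxy}methyl)-2-oxo-2H-pyran-4-yl]methyl}-4-(3,4-dimethoxybenzyl)dihydrofuran-2(3H)-one, via enol ester 12 (not isolated)
Conditions: Ph3PAuCl (5 mol %), AgOTf (5 mol %), 11 (3 equiv), CH2Cl2, rt, dark
Reagents that add atoms: none
Why: Cationic monovalent gold (Ph3PAu+ from Ph3PAuCl and AgOTf) first activates the electron-richer terminal alkyne of 11, and the carboxylic acid of 10 adds in the Markovnikov sense to give the 2-substituted vinyl ester 12 (O1'–C6' bond). Gold then binds the ynoate of 12, the CH2 terminus of the enol ester attacks the β-carbon C4' in a 6-endo-dig closure (C4'–C5' bond), and the resulting oxocarbenium ion loses the C5' proton and is protodeaurated at C3' to give the aromatic pyrone. The closest known reaction type is the gold-catalysed coupling of alk-2-ynoic acids with terminal alkynes to 4,6-disubstituted 2-pyrones, here applied to a 4-alkyl ynoic acid and a propargylic silyl ether. No stereocentre is formed, and the neutral, non-basic medium should leave C3 and C4 of the lactone as set. The step needs Markovnikov regiochemistry in the acid addition and 6-endo rather than 5-exo closure: the first is secured by the terminal alkyne, where positive charge builds on the substituted carbon, and the second by the polarisation of the ynoate, whose electrophilic β-carbon lies six atoms from the nucleophilic CH2. C6' is carried as a silyloxymethyl group because an alkyne already at the carboxyl oxidation level would be too electron-poor to accept the acid, and the excess of 11 is meant to outrun intramolecular capture of the activated ynoate by the veratryl ring.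

Step 7
Reactants: 13 (3R,4R)-3-{[6-({[tert-butyl(dimethyl)silyl]oxy}methyl)-2-oxo-2H-pyran-4-yl]methyl}-4-(3,4-dimethoxybenzyl)dihydrofuran-2(3H)-one
Product: 14 (3R,4R)-4-(3,4-dimethoxybenzyl)-3-{[6-(hydroxymethyl)-2-oxo-2H-pyran-4-yl]methyl}dihydrofuran-2(3H)-one
Conditions: HF·pyridine, pyridine, THF, 0 °C → rt
Reagents that add atoms: none
Why: Fluoride-mediated silyl ether cleavage under buffered, mildly acidic conditions, which breaks the Si–O bond while sparing the base-sensitive pyrone, the lactone and the epimerisable C3 centre that unbuffered tetrabutylammonium fluoride could endanger.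

Step 8
Reactants: 14 (3R,4R)-4-(3,4-dimethoxybenzyl)-3-{[6-(hydroxymethyl)-2-oxo-2H-pyran-4-yl]methyl}dihydrofuran-2(3H)-one
Product: 15 4-{[(3R,4R)-4-(3,4-dimethoxybenzyl)-2-oxotetrahydrofuran-3-yl]methyl}-2-oxo-2H-pyran-6-carbaldehyde
Conditions: Dess–Martin periodinane (1.3 equiv), CH2Cl2, 0 °C → rt
Reagents that add atoms: none
Why: Dess–Martin oxidation, in which ligand exchange at the hypervalent iodine and internal deprotonation convert the primary allylic-type alcohol to the aldehyde under near-neutral conditions, without over-oxidation and without enolisation at C3.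

Step 9
Reactants: 15 4-{[(3R,4R)-4-(3,4-dimethoxybenzyl)-2-oxotetrahydrofuran-3-yl]methyl}-2-oxo-2H-pyran-6-carbaldehyde
Product: 16 4-{[(3R,4R)-4-(3,4-dimethoxybenzyl)-2-oxotetrahydrofuran-3-yl]methyl}-2-oxo-2H-pyran-6-carboxylic acid
Conditions: NaClO2, NaH2PO4, 2-methyl-2-butene (10 equiv), t-BuOH/H2O, 0 °C → rt
Reagents that add atoms: sodium chlorite, [Na+].[O-]Cl=O
Why: Pinnick oxidation, in which chlorous acid adds to the electron-poor aldehyde and fragments to the carboxylic acid and HOCl, the alkene scavenger removing HOCl before it can chlorinate the veratryl ring and the buffered medium sparing both lactone rings.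

**Compound list**

1 | veratraldehyde (3,4-dimethoxybenzaldehyde) | COc1ccc(C=O)cc1OC | starting material
2 | dimethyl succinate | COC(=O)CCC(=O)OC | starting material
3 | (E)-4-(3,4-dimethoxyphenyl)-3-(methoxycarbonyl)but-3-enoic acid | COC(=O)/C(CC(=O)O)=C/c1ccc(OC)c(OC)c1 | intermediate
4 | (R)-4-(3,4-dimethoxyphenyl)-3-(methoxycarbonyl)butanoic acid | COC(=O)[C@@H](CC(=O)O)Cc1ccc(OC)c(OC)c1 | intermediate
5 | (R)-4-(3,4-dimethoxyphenyl)-3-(hydroxymethyl)butanoic acid (hydroxy acid, formed in the flask) | OC[C@@H](CC(=O)O)Cc1ccc(OC)c(OC)c1 | intermediate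
6 | (R)-4-(3,4-dimethoxybenzyl)dihydrofuran-2(3H)-one | COc1ccc(C[C@H]2COC(=O)C2)cc1OC | intermediate
7 | 3-bromo-1-(trimethylsilyl)prop-1-yne | C[Si](C)(C)C#CCBr | starting material
8 | lithium (R)-4-(3,4-dimethoxybenzyl)-4,5-dihydrofuran-2-olate (lithium enolate, formed in the flask) | COc1ccc(C[C@H]2COC(O[Li])=C2)cc1OC | intermediate
9 | (3R,4R)-4-(3,4-dimethoxybenzyl)-3-[3-(trimethylsilyl)prop-2-yn-1-yl]dihydrofuran-2(3H)-one | COc1ccc(C[C@H]2COC(=O)[C@@H]2CC#C[Si](C)(C)C)cc1OC | intermediate
10 | 4-[(3R,4R)-4-(3,4-dimethoxybenzyl)-2-oxotetrahydrofuran-3-yl]but-2-ynoic acid | COc1ccc(C[C@H]2COC(=O)[C@@H]2CC#CC(=O)O)cc1OC | intermediate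
11 | tert-butyldimethyl(prop-2-yn-1-yloxy)silane | C#CCO[Si](C)(C)C(C)(C)C | starting material
12 | 3-[(tert-butyldimethylsilyl)oxy]prop-1-en-2-yl 4-[(3R,4R)-4-(3,4-dimethoxybenzyl)-2-oxotetrahydrofuran-3-yl]but-2-ynoate (enol ester, formed in the flask) | COc1ccc(C[C@H]2COC(=O)[C@@H]2CC#CC(=O)OC(=C)CO[Si](C)(C)C(C)(C)C)cc1OC | intermediate
13 | (3R,4R)-3-{[6-({[tert-butyl(dimethyl)silyl]oxy}methyl)-2-oxo-2H-pyran-4-yl]methyl}-4-(3,4-dimethoxybenzyl)dihydrofuran-2(3H)-one | COc1ccc(C[C@H]2COC(=O)[C@@H]2Cc2cc(CO[Si](C)(C)C(C)(C)C)oc(=O)c2)cc1OC | intermediate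
14 | (3R,4R)-4-(3,4-dimethoxybenzyl)-3-{[6-(hydroxymethyl)-2-oxo-2H-pyran-4-yl]methyl}dihydrofuran-2(3H)-one | COc1ccc(C[C@H]2COC(=O)[C@@H]2Cc2cc(CO)oc(=O)c2)cc1OC | intermediate
15 | 4-{[(3R,4R)-4-(3,4-dimethoxybenzyl)-2-oxotetrahydrofuran-3-yl]methyl}-2-oxo-2H-pyran-6-carbaldehyde | COc1ccc(C[C@H]2COC(=O)[C@@H]2Cc2cc(C=O)oc(=O)c2)cc1OC | intermediate
16 | 4-{[(3R,4R)-4-(3,4-dimethoxybenzyl)-2-oxotetrahydrofuran-3-yl]methyl}-2-oxo-2H-pyran-6-carboxylic acid | COc1ccc(C[C@H]2COC(=O)[C@@H]2Cc2cc(C(=O)O)oc(=O)c2)cc1OC | target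

**Step count**

Total step count: 9 steps.
Longest linear sequence: 9 steps (veratraldehyde 1 to target 16); bromide 7 and silyl ether 11 are purchased.

**Steps most likely to fail**

Step 6 (gold cascade). The cascade may stop after the intermolecular acid addition, so that the enol ester accumulates. The gold-activated ynoate may also be captured intramolecularly by the electron-rich veratryl ring or by the lactone carbonyl before the enol ester forms, and traces of triflic acid may strip the silyl ether. The fallback brings the pyrone in intact and uses known chemistry only. It sets out from lactone 6 and comes back to the route at target 16. Diethyl oxalate and ethyl 3-methylbut-2-enoate are condensed (KOEt, EtOH/Et2O; then HCl, heat) to ethyl 4-methyl-2-oxo-2H-pyran-6-carboxylate F1. Wohl–Ziegler bromination (NBS, AIBN, PhCF3, reflux) should give ethyl 4-(bromomethyl)-2-oxo-2H-pyran-6-carboxylate F2. The lithium enolate 8 of lactone 6 is then alkylated with F2 at −78 °C, again anti to the veratryl group, to give ethyl 4-{[(3R,4R)-4-(3,4-dimethoxybenzyl)-2-oxotetrahydrofuran-3-yl]methyl}-2-oxo-2H-pyran-6-carboxylate F3. Acidic hydrolysis of the ethyl ester (6 M HCl, dioxane, 60 °C), under which the γ-lactone stays closed, gives 16.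

Step 5 (desilylative carboxylation). Protodesilylation by adventitious water may outrun capture of the alkynyl anion equivalent by CO2, and the basic fluoride medium may isomerise the skipped ynoate to an allenoate. The fallback brings the carboxyl carbon in with the electrophile at the alcohol oxidation level. It sets out from lactone 6 and comes back to the route at acid 10. But-2-yne-1,4-diol is monosilylated (NaH, TBSCl, THF) to 4-[(tert-butyldimethylsilyl)oxy]but-2-yn-1-ol F4, which an Appel reaction (CBr4, PPh3, CH2Cl2) converts to [(4-bromobut-2-yn-1-yl)oxy](tert-butyl)dimethylsilane F5. Enolate 8 of lactone 6 is alkylated with F5 under the conditions of step 4 to give (3R,4R)-3-{4-[(tert-butyldimethylsilyl)oxy]but-2-yn-1-yl}-4-(3,4-dimethoxybenzyl)dihydrofuran-2(3H)-one F6. HF·pyridine then frees (3R,4R)-4-(3,4-dimethoxybenzyl)-3-(4-hydroxybut-2-yn-1-yl)dihydrofuran-2(3H)-one F7. Dess–Martin oxidation gives 4-[(3R,4R)-4-(3,4-dimethoxybenzyl)-2-oxotetrahydrofuran-3-yl]but-2-ynal F8, and Pinnick oxidation (NaClO2, NaH2PO4, 2-methyl-2-butene) gives acid 10.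

Step 8 (oxidation to the 6-formylpyrone). The oxidation may not stop cleanly: the electron-poor aldehyde hydrates readily, may be partly over-oxidised and may degrade on chromatography. The fallback avoids the free aldehyde altogether. It sets out from alcohol 14 and comes back to the route at target 16. Alcohol 14 is oxidised in one flask with TEMPO (0.2 equiv) and PhI(OAc)2 (2.2 equiv) in MeCN/H2O at rt, the oxoammonium species oxidising first the alcohol and then the aldehyde hydrate as it forms. No new compound is made.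

**Further compounds**

F1 | step 6 | ethyl 4-methyl-2-oxo-2H-pyran-6-carboxylate | CCOC(=O)c1cc(C)cc(=O)o1
F2 | step 6 | ethyl 4-(bromomethyl)-2-oxo-2H-pyran-6-carboxylate | CCOC(=O)c1cc(CBr)cc(=O)o1
F3 | step 6 | ethyl 4-{[(3R,4R)-4-(3,4-dimethoxybenzyl)-2-oxotetrahydrofuran-3-yl]methyl}-2-oxo-2H-pyran-6-carboxylate | COc1ccc(C[C@H]2COC(=O)[C@@H]2Cc2cc(C(=O)OCC)oc(=O)c2)cc1OC
F4 | step 5 | 4-[(tert-butyldimethylsilyl)oxy]but-2-yn-1-ol | OCC#CCO[Si](C)(C)C(C)(C)C
F5 | step 5 | [(4-bromobut-2-yn-1-yl)oxy](tert-butyl)dimethylsilane | BrCC#CCO[Si](C)(C)C(C)(C)C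
F6 | step 5 | (3R,4R)-3-{4-[(tert-butyldimethylsilyl)oxy]but-2-yn-1-yl}-4-(3,4-dimethoxybenzyl)dihydrofuran-2(3H)-one | COc1ccc(C[C@H]2COC(=O)[C@@H]2CC#CCO[Si](C)(C)C(C)(C)C)cc1OC
F7 | step 5 | (3R,4R)-4-(3,4-dimethoxybenzyl)-3-(4-hydroxybut-2-yn-1-yl)dihydrofuran-2(3H)-one | COc1ccc(C[C@H]2COC(=O)[C@@H]2CC#CCO)cc1OC
F8 | step 5 | 4-[(3R,4R)-4-(3,4-dimethoxybenzyl)-2-oxotetrahydrofuran-3-yl]but-2-ynal | COc1ccc(C[C@H]2COC(=O)[C@@H]2CC#CC=O)cc1OC
F0 | step 8 | none | none
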